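At late times each electrophile turned to target has set one acid free, and the free base charged, 0.0750 M, is half of the electrophile charged, 0.15 M, so free base is this flask's limiting reagent for the acid, and the nucleophile takes the excess.

electrophile 0.15 M; free base 0.0750 M; gas 17 mM (held); time 20 s

    electrophile + target ⇌ idle adduct B, settled at all times (K1 = 10.2 L mol⁻¹)
    nucleophile + acid set free ⇌ idle adduct A, settled at all times (K2 = 2540 L mol⁻¹)
    electrophile + nucleophile → acid set free + target (k3 = 1.98 L mol⁻¹ s⁻¹)
    nucleophile + acid set free ⇌ protonated nucleophile, settled at all times (K4 = 10600 L mol⁻¹)
    gas ⇌ nucleophile, rate k5*(csat - [nucleophile]) (k5 = 0.721 s⁻¹, csat = 17 mM)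
    acid set free + free base ⇌ salt of the base, settled at all times (K6 = 6.5 × 10⁵ L mol⁻¹)

- part of the electrophile that has reacted at 20 s
- share of free nucleophile in free nucleophile and protonated nucleophile together, at 20 s

- percent here means electrophile units held: one idle adduct B counts as two
- what is said of target includes idle adduct B
- what is said of acid set free includes idle adduct A
- at the start none of nucleophile is dissolved
- in an amount of target, one idle adduct B counts as one target
- what has gone from electrophile into another species counts as reacted, even if it can come back
- run time (flask): 20 s

1. The level. In this flask the excess acid, 0.0750 M, ends on dissolved nucleophile, shared between protonated nucleophile and idle adduct A, while the gas holds free nucleophile near 17 mM. On this reckoning the free share runs towards 21.9%.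

2. The rule. Free base and nucleophile draw on one pool of acid, so [protonated nucleophile]/[nucleophile] equals [salt of the base]/[free base] times the buffer ratio, the nucleophile's protonation constant over the free base's salt constant, 0.0163.

3. The crossing. Free and protonated nucleophile stand equal at [salt of the base]/[free base] = 61.3, with 1.60% of the free base left.

4. The start. Dissolved nucleophile rises from nothing with a time constant of about 0.982 s, which is shorter than the time asked, towards the balance of inflow and consumption at the charged [electrophile], [nucleophile] = 0.0120 M. At that balance target grows at 0.00358 M s⁻¹.

5. The knee. At the start free base binds acid far more strongly, 49000, than nucleophile does, 128, so [salt of the base] follows target. Reckoned at the starting slope, the charged free base is taken up in 21.0 s, later than 20 s.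

6. My reckoning. Treating the electrophile as pseudo-first-order at that [nucleophile] gives 0.0569 M of target, and the rule then gives a free share of 95.1%. It does not count idle adduct B, so it offers no figure for the part reacted.

The forecast puts the part reacted at 51% (47% to 55%) and the free share at 96.3% (95% to 97.3%), a free share higher than mine, holding that the free base “buffers the acid at a few µM”.

The flask gives 49.9% reacted and a free share of 96.5%, both inside the forecast's ranges. At 20.0 s this flask holds 0.0516 M of salt of the base with 31.2% of its free base left, so the buffer ratio puts protonated nucleophile at 3.59% of free nucleophile. The neighbour charged with 0.019 M of free base has 0.818% of it left beside 0.0188 M of salt of the base. There the ratio gives 1.97 protonated nucleophile per free nucleophile, and the free share stands at 33.6%.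

(All constants were drawn at random within sensible limits; the run is a simulation.)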